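Readings and results were computed with made-up constants, and the scatter is random.

"Divide a reading by its time: what do you have?"

| setting | noon | dawn | Thursday's | Sunday's | Monday's | Wednesday's |
|---|---|---|---|---|---|---|
| starting material | 15 mM | 33 mM | 22 mM | 22 mM | 22 mM | 22 mM |
| reagent | 39.6 mM | 39.6 mM | 39.6 mM | 39.6 mM | 39.6 mM | 39.6 mM |
| capture agent | 1.1 mM | 1.1 mM | 1.10 mM | 1.10 mM | 1.10 mM | 1.10 mM |
| temperature | 58 °C | 74 °C | 65 °C | 50 °C | 80 °C |  |
| remark | run made earlier | run made earlier |  |  |  | at 50 °C until 4.0 min, from then on at 80 °C |
| time |  |  | 5.0 min | 5.0 min | 5.0 min | 5.0 min |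

| run | time / min | target / % |
|---|---|---|
| noon | 0.333 | 1.7 |
| noon | 0.667 | 3.0 |
| noon | 1.00 | 5.2 |
| noon | 2.00 | 6.5 |
| noon | 4.00 | 10.4 |
| dawn | 0.200 | 0 |
| dawn | 0.667 | 1.0 |
| dawn | 1.33 | 2.1 |
| dawn | 2.00 | 4.0 |
| dawn | 2.50 | 3.5 |

(scatter of a reading: 1 percentage point)

- which flask leads in amount of target, in percent of the starting material charged ("all alike" within 1.5 percentage points) (Thursday's / Sunday's / Monday's / Wednesday's / all alike)
- how much target is there at the end, in percent of the starting material charged: Thursday's
- how much target is there at the end, in percent of the starting material charged: Sunday's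
- how much target is there at the end, in percent of the starting material charged: Monday's
- how much target is there at the end, in percent of the starting material charged: Wednesday's

- the analysis behind the earlier runs scatters by 1 percentage point, standard deviation

"A pace, in percent of the charge per minute. The noon run, at 58 °C, stands at 10.4% after 4.00 min, and the dawn run, at 74 °C, at 3.5% after 2.50 min."

"Which pace is larger?"

"Noon's, the cooler run's. I call f = 1.86 the fade, the noon pace over the dawn pace. It is the factor lost from the noon run to the dawn run."

"But dawn also held 33 mM of starting material against noon's 15 mM."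

"Yes, so f mixes charge with heat, and it rests on two readings, each with a scatter of 1 percentage point. Taken at face value, it is a negative apparent activation energy."

"And the noon readings slow down. Can you trust a steady pace?"

"Not for the level. I reckon target by itself at a steady pace, so my levels are loose. The four flasks share one charge, though, and a level drops out of a ratio. If f carries over degree by degree, which I assume, Sunday's over Monday's is f raised to their temperature step over the noon-to-dawn step, R = 3.19."

"Commit yourself."

"From noon, Sunday's at 50 °C gets 17.7% and Thursday's at 65 °C gets 9.92%. From dawn, Monday's at 80 °C gets 5.55%. Wednesday's, with 4.0 min at Sunday's pace and the rest at Monday's, gets 15.3%. So I say Sunday's leads."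

The forecast differs from this reckoning. It says all alike, with 9% for Thursday's, 8% for Sunday's, 10% for Monday's and 8.5% for Wednesday's, expecting “only a slight rise with temperature”.

The flasks give 7.69% for Thursday's, 12.1% for Sunday's, 3.54% for Monday's and 8.85% for Wednesday's, so Sunday's leads.

    starting material ⇌ tautomer (K = 0.343, k = 0.0507 s⁻¹, Ea = 77.0 kJ mol⁻¹, ΔH = −55.0 kJ mol⁻¹)
    starting material + reagent → isomer of the product (k = 0.0438 M⁻¹ s⁻¹, Ea = 70.0 kJ mol⁻¹)
    reagent + tautomer → target (k = 0.0742 M⁻¹ s⁻¹, Ea = 62.0 kJ mol⁻¹)
    starting material + target → side product (k = 0.105 M⁻¹ s⁻¹, Ea = 63.0 kJ mol⁻¹)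
    capture agent + tautomer → trapped intermediate (k = 0.0159 M⁻¹ s⁻¹, Ea = 66.0 kJ mol⁻¹)
    (constants at 50 °C)

Sunday's over Monday's comes out at 3.42, against R of 3.19 from f, though my Sunday's level of 17.7% stood above the flask. Now take the neighbour of Wednesday's, charged with 16 mM of reagent instead of 39.6 mM. I start from Sunday's level, give the time after 4.0 min the pace divided by R, and take the pace as proportional to reagent, an assumption the earlier runs cannot test, since both held 39.6 mM. That gives 4.20%. The neighbour gave 3.35%.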